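## Structural features

Silyhermin B is a flavanolignan: a 2,3-dihydro-1-benzofuran (O1, C2, C3 fused to the benzene ring C3a–C7a) is bonded through C5 to C2' of a 5,7-dihydroxychroman-4-one (primes mark the flavanone atoms). C2 carries a 4-hydroxy-3-methoxyphenyl group, C3 a CH2OH group and C7 a free phenol next to O1. C2 (R) and C3 (S) are adjacent and trans; the third stereocentre, C2' (S), lies across the benzene ring and cannot be relayed from the other two. The descriptors were checked against the structures: trans-(2R,3S) in the target corresponds to trans-(2R,3R) at the acetal stage, the change at C3 being one of substituent priority only, and no structural error was found. The fragile points are these: the flavanone opens to a chalcone by retro-oxa-Michael reaction under base, which racemises C2'; O1–C2 and O1'–C2' are benzylic aryl ethers, sensitive to acid ionisation and to hydrogenolysis; the five phenols are easily oxidised; and any C3 carbonyl precursor is a β-aryloxy carbonyl compound that can expel O1. The real difficulty is therefore double: the trans C2/C3 pair must be made in one absolute sense, and the remote C2' must be set by a reagent alone under base-free conditions. The key step exploits the fact that C3 bears both the arene carbon C3a and a one-carbon branch, which is the pattern left when the arene carbon of a 2-aryl-2H-chromene moves from C4 to C3 and C4 is pushed out of the ring.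

## Logic of the disconnections

**24 to 23 and 22.** No skeletal bond is cut: four aryl O–CH2Ph bonds (23 to 24) and one O–Si bond (22 to 23) are cleaved. Benzyl ethers on all four phenols survive the trivalent iodine reagent, the organolithium and the cationic palladium catalyst, and they fall under neutral hydrogenolysis. The primary hydroxyl is held as a silyl ether, not a benzyl ether, because an alkyl benzyl ether would need longer hydrogenolysis than the two ring benzylic C–O bonds may tolerate. The demand is a hydrogenolysis that stops at the aryl benzyl ethers and a desilylation that is acidic, not basic.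

**22 to 17 and 21.** The bond cut is C5–C2', the aryl–C(sp3) bond between the two halves. This divides the molecule into two fragments of similar size, one of them (21) flat and achiral, and turns C2' into the product of a catalyst-controlled conjugate addition. The demand is an enantioselective aryl transfer to an electron-rich acceptor without base, with 17 as the limiting partner.

**21 to 19 and 18.** O1'–C2' and C2'–C3' are cut, so that C2' is removed as a one-carbon unit, and then the two O–benzyl bonds. The gain is a commercial ketone. The demand is a bis-benzylation that spares the chelated hydroxyl which later closes the pyranone.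

**17 to 14, 13 and 11.** The C–B bond is traced to C–Br (14), the O–Si bond is removed (13), and the CH2OH carbon is taken back to the acetal oxidation level (11), with 12 as a transient link. Bromine is chosen because it is inert to every earlier reagent and convertible to boron afterwards. The demand is that 12 be reduced as soon as it forms, since it is a β-aryloxy aldehyde.

**11 to 10 (strategic cut).** C3–C3a is cut and C4–C4a restored, which puts the acetal carbon back into a six-membered ring as C4 of an alkene. Two adjacent stereocentres are reduced to one, and that one (C2) is an allylic, benzylic ether carbon open to catalytic asymmetric arylation. The demand is anti addition of iodine relative to the C2 aryl group and migration of the ring arene carbon in preference to the C2 aryl group.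

**10 to 7 and 8.** The C2–aryl bond is cut to an oxocarbenium precursor (7) and an electron-rich aryl boron nucleophile (8). The gain is a racemic acetal whose stereocentre is erased on ionisation, so a chiral catalyst can set C2. The demand is face-selective aryl delivery; the benzyl ether on 8 keeps the arene nucleophilic.

**7 to 5, 3, 2 and 1.** The acetal C–O bond goes back to the lactone carbonyl (5); C3=C4 and the lactone C–O go back to an aldehyde and a two-carbon ylide (3); then C–Br (2) and O–benzyl (1) are cut. Benzylation precedes bromination so that bromine enters para to the only free hydroxyl. The demand is mono-alkylation of the catechol at the 3-oxygen.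

## Other disconnections considered

**Alternative 1:** The cut is C4a'–C8a' inside ring A, so the phloroglucinol ring is unravelled to the open-chain triketo ester A2, which already carries the finished dihydrobenzofuran and a silyloxy group on C9.
- Forward key step: Mg(OMe)2 in methanol would chelate the polyketo chain and fold it in the Claisen mode (C6 onto the ester carbon C1); loss of methoxide and enolisation would aromatise the new carbocycle to the acylphloroglucinol A1. Desilylation and a Mitsunobu closure with inversion of the (R)-carbinol would then give the (2S)-flavanone.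
- In favour: ring A appears with its hydroxyls free, which saves two benzyl ethers; the carbinol centre could be set by a dependable aldol or ketone-reduction method; the logic follows the biosynthesis.
- Against: A2 has four carbonyl groups of similar reactivity and can also fold in the aldol mode (C2 onto C7, a resorcylate) or lactonise to a pyrone. The basic medium can eliminate the β-silyloxy group of A2 or A1 to a chalcone, which erases the stereocentre. The Mitsunobu closure of a benzylic β-hydroxy ketone competes with dehydration. A1 carries an alkyl benzyl ether that is slow to hydrogenolyse, and the alternative does not make the dihydrobenzofuran at all.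
- Comparison, structure: both plans pass through a flavanone with the same three stereocentres; the chosen plan takes ring A from a commercial ketone, the alternative builds it.
- Comparison, mechanism: the chosen 1,2-shift is stereospecific and directed by orbital alignment, while the fold of A2 depends on how a flexible chain chelates.
- Comparison, step economy: the alternative is longer, because A2 needs repeated acylations of polyanions.
- The alternative is the better in protecting-group economy on ring A and in avoiding an aryl transfer to a deactivated chromone. It is the equal in the number of asymmetric operations (two).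

**Alternative 2:** The cut is C2'–C3' of the pyranone. The precursor is the 4-methylene-1,3-benzodioxine A4, in which the two halves are tied through an acetal carbon; the product A3 is the same compound as 22.
- Forward key step: the chiral aluminium Lewis acid from Me2AlCl and a 3,3'-disubstituted binaphthol would bind the enol ether oxygen. The C–O bond of the acetal would break to an aryl-stabilised oxocarbenium ion paired with an aluminium enolate, and the enolate CH2 carbon would close on C2' to give the chromanone (Petasis–Ferrier rearrangement).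
- In favour: the new C–C bond forms intramolecularly between tethered partners; no boron reagent and no palladium are needed; A4 would be assembled by acetal formation between the two halves followed by carbonyl methylenation with Cp2TiMe2; the endgame from A3 is the one already planned.
- Against: the acetal stereocentre is lost on ionisation, so the configuration of C2' would rest wholly on the chiral counter-ion, for which a high and predictable selectivity cannot be claimed. The strong Lewis acid threatens the benzyl ether peri to the carbonyl, the silyl ether and the para-oxygenated benzylic O1–C2 bond. The oxocarbenium ion could attack the electron-rich ring A carbons instead of the enolate carbon, and the product can reopen to a chalcone under Lewis acid.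
- Comparison, structure: equal, since both plans join the same two halves and meet at 22.
- Comparison, mechanism: the chosen carbopalladation of 21 within a chiral ligand pocket has a clear stereochemical model; the ion-pair recombination has none of comparable reliability.
- Comparison, step economy: about equal (formylation, acetalisation, methylenation and rearrangement against borylation, addition and two steps to 21).
- The alternative is the better in using no precious metal for the fragment union.

**Alternative 3:** The cut is O1–C2 of the dihydrofuran. The precursor is the open 1,2-diarylpropane A6, with free guaiacol and free ortho phenol, and the product is the aldehyde A5.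
- Forward key step: Ag2O would oxidise the 4-alkyl-2-methoxyphenol of A6 to its para-quinone methide, and the phenol oxygen on C7a would add to the methide carbon (5-exo-trig), closing the ring to trans-A5 under control by C3.
- In favour: the ring forms under mild, nearly neutral conditions, following the biosynthetic logic; the guaiacol needs no protecting group; A5 carries an aldehyde as a handle for ring C.
- Against: A6 must already contain C3 as a single enantiomer, so a separate asymmetric synthesis of a 1,2-diarylpropane is required. That centre is α to the methide carbon and benzylic, so tautomerisation of the quinone methide to a stilbene would racemise it. Two free phenols and an aldehyde are exposed to the oxidant, which invites over-oxidation and intermolecular capture. The aldehyde handle leads to the flavanone through a chalcone, where C2' is hard to control.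
- Comparison, structure: equal in the number of asymmetric operations for C2/C3 (one each).
- Comparison, mechanism: the chosen plan creates C3 and fixes its relation to C2 in the same stereospecific step, and C3 is never adjacent to a cationic or methide carbon afterwards; the alternative sets C2 by substrate control from a centre that the reactive intermediate can erase.
- Comparison, step economy: about equal up to the dihydrobenzofuran.
- The alternative is the better in protecting-group count and in avoiding a hypervalent iodine oxidant.

Key step: step 6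

Assumption: the sense of induction of the two chiral catalysts is taken by analogy (the (2R,3R)-tartaric acid monoamide is assumed to give (R)-10 and (R)-t-BuPyOx the (S)-flavanone); if either sense proves opposite, the mirror-image catalyst is used; boronic acid 8 is taken to be a catalogue compound.

## Route

Step 1
Reactants: 1 2,3-dihydroxybenzaldehyde
Product: 2 3-(benzyloxy)-2-hydroxybenzaldehyde
Conditions: NaH (2.2 equiv), DMSO, rt; BnBr (1.0 equiv), rt; aq. HCl work-up
Reagents that add atoms: benzyl bromide, BrCc1ccccc1
Why: Williamson etherification of the dianion: the 2-phenoxide is delocalised into and chelated by the formyl group, so the single equivalent of halide should be taken by the more nucleophilic 3-phenoxide.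

Step 2
Reactants: 2 3-(benzyloxy)-2-hydroxybenzaldehyde
Product: 3 3-(benzyloxy)-5-bromo-2-hydroxybenzaldehyde
Conditions: Br2 (1.05 equiv), NaOAc, AcOH, rt
Reagents that add atoms: bromine, BrBr
Why: Electrophilic aromatic bromination para to the free hydroxyl, the one activated position that is neither ortho nor para to the formyl group, as in the bromination of 2-hydroxy-3-methoxybenzaldehyde; placing it after the benzylation leaves a single strong director.

Step 3
Reactants: 3 3-(benzyloxy)-5-bromo-2-hydroxybenzaldehyde
Product: 5 8-(benzyloxy)-6-bromo-2H-chromen-2-one, via cinnamate ester 4 (not isolated)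
Conditions: Ph3P=CHCO2Et (1.2 equiv), PhNEt2, reflux
Reagents that add atoms: ethyl (triphenylphosphoranylidene)acetate, CCOC(=O)C=P(c1ccccc1)(c1ccccc1)c1ccccc1
Why: Wittig olefination of the salicylaldehyde; at the reflux temperature of N,N-diethylaniline the mainly (E)-cinnamate isomerises and lactonises with loss of ethanol to the coumarin.

Step 4
Reactants: 5 8-(benzyloxy)-6-bromo-2H-chromen-2-one
Product: 7 8-(benzyloxy)-6-bromo-2-ethoxy-2H-chromene (racemic), via lactol 6 (not isolated)
Conditions: i-Bu2AlH (1.1 equiv), CH2Cl2, −78 °C; aq. potassium sodium tartrate (KNaC4H4O6); crude lactol, EtOH, PPTS (cat.), 4 Å MS, rt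
Reagents that add atoms: ethanol, CCO
Why: Partial reduction of the lactone stops at the aluminium hemiacetal at low temperature; acid-catalysed exchange of the lactol with ethanol through the 1-benzopyrylium ion should give the mixed acetal, which is handled on base-washed silica.

Step 5
Reactants: 7 8-(benzyloxy)-6-bromo-2-ethoxy-2H-chromene (racemic); 8 [4-(benzyloxy)-3-methoxyphenyl]boronic acid
Product: 10 (2R)-8-(benzyloxy)-2-[4-(benzyloxy)-3-methoxyphenyl]-6-bromo-2H-chromene, via diethyl boronate 9 (not isolated)
Conditions: 8 (1.5 equiv), EtOH, 4 Å MS, then evaporation; 7, (2R,3R)-4-(dibenzylamino)-2,3-dihydroxy-4-oxobutanoic acid (10 mol %), Yb(OTf)3 (5 mol %), EtOAc, −20 to 4 °C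
Reagents that add atoms: none
Why: Petasis-type addition of an aryl boronate to an oxocarbenium ion: the acid pair ionises the acetal to the achiral 1-benzopyrylium ion, and the boronate, bound to the chiral hydroxy acid as a dioxaborolane, delivers the electron-rich aryl group to one face of C2. The catalyst alone sets C2 (R), since the stereocentre of 7 is erased on ionisation.

Step 6
Reactants: 10 (2R)-8-(benzyloxy)-2-[4-(benzyloxy)-3-methoxyphenyl]-6-bromo-2H-chromene
Product: 11 (2R,3R)-7-(benzyloxy)-2-[4-(benzyloxy)-3-methoxyphenyl]-5-bromo-3-(dimethoxymethyl)-2,3-dihydro-1-benzofuran (trans)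
Conditions: PhI(OH)OTs (1.2 equiv), HC(OMe)3/MeOH, 0 °C to rt; aq. NaHCO3
Reagents that add atoms: methanol, CO (the methoxy groups may equally be delivered by the co-solvent trimethyl orthoformate, COC(OC)OC)
Why: The electrophilic trivalent iodine of PhI(OH)OTs attacks C3, the nucleophilic terminus of the alkene conjugated with O1 through the arene, on the face opposite the C2 aryl group, and methanol caps the O1-stabilised benzylic cation at C4 anti to iodine. In the resulting all-equatorial half-chair the C3–I bond is antiperiplanar to the ring bond C4–C4a, so the arene carbon C4a shifts to C3 through a phenonium ion as iodobenzene (monovalent iodine) departs, and the methoxy-stabilised cation left on C4 is captured by methanol as the dimethyl acetal while the orthoformate removes water. The closest known reactions are the contraction of 1,2-dihydronaphthalenes to trans-indane acetals by the same reagent and, in trimethyl orthoformate, the contraction of flavanones (through their 4-methoxy-2H-chromene enol ethers) to methyl trans-2-aryl-2,3-dihydrobenzofuran-3-carboxylates. The five-membered ring is not closed by a cyclisation but by a suprafacial 1,2-shift, C3–C3a forming as C4–C4a breaks, with transient three-membered bridging in the phenonium ion. C3 is the new stereocentre: C2 directs iodine to the opposite face and the shift inverts C3, so the extruded acetal carbon ends trans to the aryl group (2R,3R), and C2 itself is not touched. The step needs the alkene to react before the two benzyloxy arenes, which its higher nucleophilicity, the low temperature and the near-stoichiometric oxidant should secure. It also needs migration of C4a to beat migration of the C2 aryl group, solvolytic dimethoxylation and hydride loss from C2: the equatorial C–I bond aligns only ring bonds, O1 ortho to C4a raises its migratory aptitude, and the orthoformate-rich, weakly nucleophilic medium disfavours direct displacement.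

Step 7
Reactants: 11 (2R,3R)-7-(benzyloxy)-2-[4-(benzyloxy)-3-methoxyphenyl]-5-bromo-3-(dimethoxymethyl)-2,3-dihydro-1-benzofuran (trans)
Product: 13 [(2R,3S)-7-(benzyloxy)-2-[4-(benzyloxy)-3-methoxyphenyl]-5-bromo-2,3-dihydro-1-benzofuran-3-yl]methanol (trans), via aldehyde 12 (not isolated)
Conditions: 2 M aq. HCl, THF, rt; then NaHCO3 to pH 7–8, NaBH4, MeOH, 0 °C
Reagents that add atoms: water, O
Why: Acid hydrolysis of the acetal gives the aldehyde, in which any cis isomer can equilibrate to trans by enolisation; immediate borohydride reduction at 0 °C should convert it into the primary alcohol before base-induced β-elimination of O1 can start. Neither stereocentre changes in space; the C3 descriptor becomes S for priority reasons only.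

Step 8
Reactants: 13 [(2R,3S)-7-(benzyloxy)-2-[4-(benzyloxy)-3-methoxyphenyl]-5-bromo-2,3-dihydro-1-benzofuran-3-yl]methanol (trans)
Product: 14 tert-butyl{[(2R,3S)-7-(benzyloxy)-2-[4-(benzyloxy)-3-methoxyphenyl]-5-bromo-2,3-dihydro-1-benzofuran-3-yl]methoxy}dimethylsilane
Conditions: TBSCl (1.2 equiv), imidazole (2.5 equiv), DMF, rt
Reagents that add atoms: tert-butyldimethylsilyl chloride, CC(C)(C)[Si](C)(C)Cl
Why: Standard silylation of a primary alcohol; the silyl ether removes the acidic proton before the lithiation and shields the alcohol from palladium-mediated oxidation in step 12.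

Step 9
Reactants: 14 tert-butyl{[(2R,3S)-7-(benzyloxy)-2-[4-(benzyloxy)-3-methoxyphenyl]-5-bromo-2,3-dihydro-1-benzofuran-3-yl]methoxy}dimethylsilane
Product: 17 [(2R,3S)-7-(benzyloxy)-2-[4-(benzyloxy)-3-methoxyphenyl]-3-{[(tert-butyldimethylsilyl)oxy]methyl}-2,3-dihydro-1-benzofuran-5-yl]boronic acid, via aryllithium 15 (not isolated), via lithium triisopropoxyborate 16 (not isolated)
Conditions: B(Oi-Pr)3 (1.5 equiv), n-BuLi (1.1 equiv, added last), THF, −78 to 0 °C; aq. NH4Cl
Reagents that add atoms: triisopropyl borate, CC(C)OB(OC(C)C)OC(C)C; water, O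
Why: Bromine–lithium exchange is faster than any deprotonation at −78 °C, and with the borate already present the aryllithium is trapped as the ate complex as it forms; mild hydrolysis should release the boronic acid, the form that transmetalates readily in step 12.

Step 10
Reactants: 18 1-(2,4,6-trihydroxyphenyl)ethan-1-one
Product: 19 1-[2,4-bis(benzyloxy)-6-hydroxyphenyl]ethan-1-one
Conditions: BnBr (2.1 equiv), K2CO3 (2.2 equiv), DMF, rt
Reagents that add atoms: benzyl bromide, BrCc1ccccc1
Why: Williamson etherification; one ortho hydroxyl stays hydrogen-bonded to the acetyl group and is the least nucleophilic, so two equivalents of halide should leave it free for the later ring closure.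

Step 11
Reactants: 19 1-[2,4-bis(benzyloxy)-6-hydroxyphenyl]ethan-1-one
Product: 21 5,7-bis(benzyloxy)-4H-chromen-4-one, via enaminone 20 (not isolated)
Conditions: Me2NCH(OMe)2 (3 equiv), toluene, 100 °C; evaporation; conc. HCl, CH2Cl2, rt
Reagents that add atoms: N,N-dimethylformamide dimethyl acetal, COC(OC)N(C)C
Why: Condensation of the acetyl methyl group with the formamide acetal gives the enaminone; acid then promotes addition of the ortho phenol to the β-carbon and loss of dimethylamine, the standard enaminone route to 3-unsubstituted chromones.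

Step 12
Reactants: 17 [(2R,3S)-7-(benzyloxy)-2-[4-(benzyloxy)-3-methoxyphenyl]-3-{[(tert-butyldimethylsilyl)oxy]methyl}-2,3-dihydro-1-benzofuran-5-yl]boronic acid; 21 5,7-bis(benzyloxy)-4H-chromen-4-one
Product: 22 (2S)-5,7-bis(benzyloxy)-2-[(2R,3S)-7-(benzyloxy)-2-[4-(benzyloxy)-3-methoxyphenyl]-3-{[(tert-butyldimethylsilyl)oxy]methyl}-2,3-dihydro-1-benzofuran-5-yl]-2,3-dihydro-4H-chromen-4-one
Conditions: 17 (1.0 equiv), 21 (1.5 equiv), Pd(OCOCF3)2 (10 mol %), (R)-4-tert-butyl-2-(pyridin-2-yl)-4,5-dihydro-1,3-oxazole [(R)-t-BuPyOx, 12 mol %], NH4PF6 (30 mol %), H2O (5 equiv), ClCH2CH2Cl, 60 °C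
Reagents that add atoms: none
Why: Palladium-catalysed asymmetric conjugate addition of an arylboronic acid (the palladium counterpart of the Hayashi–Miyaura reaction): transmetalation to cationic divalent palladium, enantio-determining insertion of the chromone C2'=C3' bond within the pyridine–oxazoline pocket, then protonolysis of the palladium enolate by water. The ligand sets C2' (S) independently of the distant C2 and C3, and the absence of base keeps the flavanone closed.

Step 13
Reactants: 22 (2S)-5,7-bis(benzyloxy)-2-[(2R,3S)-7-(benzyloxy)-2-[4-(benzyloxy)-3-methoxyphenyl]-3-{[(tert-butyldimethylsilyl)oxy]methyl}-2,3-dihydro-1-benzofuran-5-yl]-2,3-dihydro-4H-chromen-4-one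
Product: 23 (2S)-5,7-bis(benzyloxy)-2-[(2R,3S)-7-(benzyloxy)-2-[4-(benzyloxy)-3-methoxyphenyl]-3-(hydroxymethyl)-2,3-dihydro-1-benzofuran-5-yl]-2,3-dihydro-4H-chromen-4-one
Conditions: 10-camphorsulfonic acid (0.2 equiv), MeOH/CH2Cl2 (1:1), 0 °C to rt
Reagents that add atoms: none
Why: Acid-catalysed methanolysis of a primary silyl ether; acid is chosen over fluoride because basic fluoride could open the flavanone to the chalcone and racemise C2'.

Step 14
Reactants: 23 (2S)-5,7-bis(benzyloxy)-2-[(2R,3S)-7-(benzyloxy)-2-[4-(benzyloxy)-3-methoxyphenyl]-3-(hydroxymethyl)-2,3-dihydro-1-benzofuran-5-yl]-2,3-dihydro-4H-chromen-4-one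
Product: 24 silyhermin B, (2S)-5,7-dihydroxy-2-[(2R,3S)-7-hydroxy-2-(4-hydroxy-3-methoxyphenyl)-3-(hydroxymethyl)-2,3-dihydro-1-benzofuran-5-yl]-2,3-dihydro-4H-chromen-4-one
Conditions: H2 (1 atm), 10 % Pd/C, EtOAc/MeOH, rt, stopped at full conversion
Reagents that add atoms: none
Why: Hydrogenolysis of four aryl benzyl ethers, the fastest class of benzyl ether to cleave, under neutral conditions that should leave the two ring benzylic C–O bonds, the ketone and all three stereocentres untouched.

## Compound list

1 | 2,3-dihydroxybenzaldehyde | O=Cc1cccc(O)c1O | starting material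
2 | 3-(benzyloxy)-2-hydroxybenzaldehyde | O=Cc1cccc(OCc2ccccc2)c1O | intermediate
3 | 3-(benzyloxy)-5-bromo-2-hydroxybenzaldehyde | O=Cc1cc(Br)cc(OCc2ccccc2)c1O | intermediate
4 | ethyl (E)-3-[3-(benzyloxy)-5-bromo-2-hydroxyphenyl]prop-2-enoate | CCOC(=O)/C=C/c1cc(Br)cc(OCc2ccccc2)c1O | intermediate
5 | 8-(benzyloxy)-6-bromo-2H-chromen-2-one | O=C1C=Cc2cc(Br)cc(OCc3ccccc3)c2O1 | intermediate
6 | 8-(benzyloxy)-6-bromo-2H-chromen-2-ol (racemic) | OC1C=Cc2cc(Br)cc(OCc3ccccc3)c2O1 | intermediate
7 | 8-(benzyloxy)-6-bromo-2-ethoxy-2H-chromene (racemic) | CCOC1C=Cc2cc(Br)cc(OCc3ccccc3)c2O1 | intermediate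
8 | [4-(benzyloxy)-3-methoxyphenyl]boronic acid | COc1cc(B(O)O)ccc1OCc1ccccc1 | starting material
9 | diethyl [4-(benzyloxy)-3-methoxyphenyl]boronate | CCOB(OCC)c1ccc(OCc2ccccc2)c(OC)c1 | intermediate
10 | (2R)-8-(benzyloxy)-2-[4-(benzyloxy)-3-methoxyphenyl]-6-bromo-2H-chromene | COc1cc([C@@H]2Oc3c(OCc4ccccc4)cc(Br)cc3C=C2)ccc1OCc1ccccc1 | intermediate
11 | (2R,3R)-7-(benzyloxy)-2-[4-(benzyloxy)-3-methoxyphenyl]-5-bromo-3-(dimethoxymethyl)-2,3-dihydro-1-benzofuran (trans) | COc1cc([C@@H]2Oc3c(OCc4ccccc4)cc(Br)cc3[C@H]2C(OC)OC)ccc1OCc1ccccc1 | intermediate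
12 | (2R,3R)-7-(benzyloxy)-2-[4-(benzyloxy)-3-methoxyphenyl]-5-bromo-2,3-dihydro-1-benzofuran-3-carbaldehyde (trans) | COc1cc([C@@H]2Oc3c(OCc4ccccc4)cc(Br)cc3[C@H]2C=O)ccc1OCc1ccccc1 | intermediate
13 | [(2R,3S)-7-(benzyloxy)-2-[4-(benzyloxy)-3-methoxyphenyl]-5-bromo-2,3-dihydro-1-benzofuran-3-yl]methanol (trans) | COc1cc([C@@H]2Oc3c(OCc4ccccc4)cc(Br)cc3[C@H]2CO)ccc1OCc1ccccc1 | intermediate
14 | tert-butyl{[(2R,3S)-7-(benzyloxy)-2-[4-(benzyloxy)-3-methoxyphenyl]-5-bromo-2,3-dihydro-1-benzofuran-3-yl]methoxy}dimethylsilane | COc1cc([C@@H]2Oc3c(OCc4ccccc4)cc(Br)cc3[C@H]2CO[Si](C)(C)C(C)(C)C)ccc1OCc1ccccc1 | intermediate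
15 | [(2R,3S)-7-(benzyloxy)-2-[4-(benzyloxy)-3-methoxyphenyl]-3-{[(tert-butyldimethylsilyl)oxy]methyl}-2,3-dihydro-1-benzofuran-5-yl]lithium | COc1cc([C@@H]2Oc3c(OCc4ccccc4)cc([Li])cc3[C@H]2CO[Si](C)(C)C(C)(C)C)ccc1OCc1ccccc1 | intermediate
16 | lithium [(2R,3S)-7-(benzyloxy)-2-[4-(benzyloxy)-3-methoxyphenyl]-3-{[(tert-butyldimethylsilyl)oxy]methyl}-2,3-dihydro-1-benzofuran-5-yl]tri(propan-2-yloxy)borate | [Li+].COc1cc([C@@H]2Oc3c(OCc4ccccc4)cc([B-](OC(C)C)(OC(C)C)OC(C)C)cc3[C@H]2CO[Si](C)(C)C(C)(C)C)ccc1OCc1ccccc1 | intermediate
17 | [(2R,3S)-7-(benzyloxy)-2-[4-(benzyloxy)-3-methoxyphenyl]-3-{[(tert-butyldimethylsilyl)oxy]methyl}-2,3-dihydro-1-benzofuran-5-yl]boronic acid | COc1cc([C@@H]2Oc3c(OCc4ccccc4)cc(B(O)O)cc3[C@H]2CO[Si](C)(C)C(C)(C)C)ccc1OCc1ccccc1 | intermediate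
18 | 1-(2,4,6-trihydroxyphenyl)ethan-1-one (2,4,6-trihydroxyacetophenone) | CC(=O)c1c(O)cc(O)cc1O | starting material
19 | 1-[2,4-bis(benzyloxy)-6-hydroxyphenyl]ethan-1-one | CC(=O)c1c(O)cc(OCc2ccccc2)cc1OCc1ccccc1 | intermediate
20 | (E)-1-[2,4-bis(benzyloxy)-6-hydroxyphenyl]-3-(dimethylamino)prop-2-en-1-one | CN(C)/C=C/C(=O)c1c(O)cc(OCc2ccccc2)cc1OCc1ccccc1 | intermediate
21 | 5,7-bis(benzyloxy)-4H-chromen-4-one | O=c1ccoc2cc(OCc3ccccc3)cc(OCc3ccccc3)c12 | intermediate
22 | (2S)-5,7-bis(benzyloxy)-2-[(2R,3S)-7-(benzyloxy)-2-[4-(benzyloxy)-3-methoxyphenyl]-3-{[(tert-butyldimethylsilyl)oxy]methyl}-2,3-dihydro-1-benzofuran-5-yl]-2,3-dihydro-4H-chromen-4-one | COc1cc([C@@H]2Oc3c(OCc4ccccc4)cc([C@@H]4CC(=O)c5c(OCc6ccccc6)cc(OCc6ccccc6)cc5O4)cc3[C@H]2CO[Si](C)(C)C(C)(C)C)ccc1OCc1ccccc1 | intermediate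
23 | (2S)-5,7-bis(benzyloxy)-2-[(2R,3S)-7-(benzyloxy)-2-[4-(benzyloxy)-3-methoxyphenyl]-3-(hydroxymethyl)-2,3-dihydro-1-benzofuran-5-yl]-2,3-dihydro-4H-chromen-4-one | COc1cc([C@@H]2Oc3c(OCc4ccccc4)cc([C@@H]4CC(=O)c5c(OCc6ccccc6)cc(OCc6ccccc6)cc5O4)cc3[C@H]2CO)ccc1OCc1ccccc1 | intermediate
24 | silyhermin B, (2S)-5,7-dihydroxy-2-[(2R,3S)-7-hydroxy-2-(4-hydroxy-3-methoxyphenyl)-3-(hydroxymethyl)-2,3-dihydro-1-benzofuran-5-yl]-2,3-dihydro-4H-chromen-4-one | COc1cc([C@@H]2Oc3c(O)cc([C@@H]4CC(=O)c5c(O)cc(O)cc5O4)cc3[C@H]2CO)ccc1O | target

## Step count and least certain steps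

Total step count: 14. Longest linear sequence: 12 (steps 1 to 9, then 12 to 14).

**Step 6 (key step).** Three processes could divert it: a competing 1,2-shift of the electron-rich C2 aryl group from the diaxial conformer of the iodine adduct; direct solvolysis of the C–I bond to a dimethoxy adduct; and oxidative or acid-induced ionisation at C2, which would erode the enantiomeric purity or aromatise the pyran ring. The fallback sets out from 10 and moves the rearrangement to the ketone oxidation level, where the contraction of 2-arylchromanones with alkoxy-substituted aryl groups is established: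
- Markovnikov hydration of the styrene-type alkene (Co(acac)2, PhSiH3, O2, THF/i-PrOH) should give the flavan-4-ol (2R)-8-(benzyloxy)-2-[4-(benzyloxy)-3-methoxyphenyl]-6-bromo-3,4-dihydro-2H-chromen-4-ol F1.
- Oxidation with Dess–Martin periodinane gives the flavanone (2R)-8-(benzyloxy)-2-[4-(benzyloxy)-3-methoxyphenyl]-6-bromo-2,3-dihydro-4H-chromen-4-one F2.
- PhI(OAc)2 with catalytic H2SO4 in HC(OMe)3 contracts the enol ether of F2 to methyl (2R,3R)-7-(benzyloxy)-2-[4-(benzyloxy)-3-methoxyphenyl]-5-bromo-2,3-dihydro-1-benzofuran-3-carboxylate F3.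
- Reduction of the ester with i-Bu2AlH (CH2Cl2, −78 °C) returns to the route at 13.

This detour also avoids the sensitive aldehyde 12.

**Step 5.** Ionisation of an acetal that carries bromine para to O1 may be slow, so an uncatalysed or poorly organised background addition could lower the facial selectivity; the acid-labile acetal may also decompose. The fallback sets out from 3:
- (E)-3-[4-(benzyloxy)-3-methoxyphenyl]prop-2-enal F4 is made from 4-(benzyloxy)-3-methoxybenzaldehyde and Ph3P=CHCHO.
- Domino oxa-Michael addition and aldol condensation of 3 with F4, under a diphenylprolinol trimethylsilyl ether with a carboxylic acid co-catalyst (iminium activation), should give (2S)-8-(benzyloxy)-2-[4-(benzyloxy)-3-methoxyphenyl]-6-bromo-2H-chromene-3-carbaldehyde F5. Its C2 has the same spatial arrangement as that of 10.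
- Tsuji–Wilkinson decarbonylation with RhCl(PPh3)3 in refluxing toluene removes the formyl group and returns to the route at 10.

**Step 12.** Insertion into the electron-rich, peri-substituted chromone may be slower than protodeboronation or homocoupling of 17, and the facial selectivity on this acceptor is untested. The fallback sets out from 14 and uses 19:
- Bromine–lithium exchange (n-BuLi, THF, −78 °C) and DMF give (2R,3S)-7-(benzyloxy)-2-[4-(benzyloxy)-3-methoxyphenyl]-3-{[(tert-butyldimethylsilyl)oxy]methyl}-2,3-dihydro-1-benzofuran-5-carbaldehyde F6.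
- Claisen–Schmidt condensation of F6 with 19 (KOH, EtOH, rt) gives the 2'-hydroxychalcone (E)-1-[2,4-bis(benzyloxy)-6-hydroxyphenyl]-3-[(2R,3S)-7-(benzyloxy)-2-[4-(benzyloxy)-3-methoxyphenyl]-3-{[(tert-butyldimethylsilyl)oxy]methyl}-2,3-dihydro-1-benzofuran-5-yl]prop-2-en-1-one F7.
- NaOAc in refluxing EtOH closes F7 by oxa-Michael addition to 22 together with its C2' epimer, (2R)-5,7-bis(benzyloxy)-2-[(2R,3S)-7-(benzyloxy)-2-[4-(benzyloxy)-3-methoxyphenyl]-3-{[(tert-butyldimethylsilyl)oxy]methyl}-2,3-dihydro-1-benzofuran-5-yl]-2,3-dihydro-4H-chromen-4-one F8.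
- The two are diastereomers and should be separable by chromatography; F8 can be re-equilibrated through F7. The route is rejoined at 22.

**Step 14.** Hydrogenolytic opening of the benzylic O1–C2 or O1'–C2' bond, or reduction of the ketone, may compete with O-debenzylation if the reaction is prolonged. The fallback sets out from 23 and is non-reductive: BCl3 with pentamethylbenzene as benzyl cation scavenger in CH2Cl2 at −78 °C should cleave the four aryl benzyl ethers directly to 24, with no new intermediate.

## Further compounds

F1 | step 6 | (2R)-8-(benzyloxy)-2-[4-(benzyloxy)-3-methoxyphenyl]-6-bromo-3,4-dihydro-2H-chromen-4-ol (mixture at C4) | COc1cc([C@@H]2Oc3c(OCc4ccccc4)cc(Br)cc3C(O)C2)ccc1OCc1ccccc1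
F2 | step 6 | (2R)-8-(benzyloxy)-2-[4-(benzyloxy)-3-methoxyphenyl]-6-bromo-2,3-dihydro-4H-chromen-4-one | COc1cc([C@@H]2Oc3c(OCc4ccccc4)cc(Br)cc3C(=O)C2)ccc1OCc1ccccc1
F3 | step 6 | methyl (2R,3R)-7-(benzyloxy)-2-[4-(benzyloxy)-3-methoxyphenyl]-5-bromo-2,3-dihydro-1-benzofuran-3-carboxylate (trans) | COc1cc([C@@H]2Oc3c(OCc4ccccc4)cc(Br)cc3[C@H]2C(=O)OC)ccc1OCc1ccccc1
F4 | step 5 | (E)-3-[4-(benzyloxy)-3-methoxyphenyl]prop-2-enal | COc1cc(/C=C/C=O)ccc1OCc1ccccc1
F5 | step 5 | (2S)-8-(benzyloxy)-2-[4-(benzyloxy)-3-methoxyphenyl]-6-bromo-2H-chromene-3-carbaldehyde | COc1cc([C@@H]2Oc3c(OCc4ccccc4)cc(Br)cc3C=C2C=O)ccc1OCc1ccccc1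
F6 | step 12 | (2R,3S)-7-(benzyloxy)-2-[4-(benzyloxy)-3-methoxyphenyl]-3-{[(tert-butyldimethylsilyl)oxy]methyl}-2,3-dihydro-1-benzofuran-5-carbaldehyde | COc1cc([C@@H]2Oc3c(OCc4ccccc4)cc(C=O)cc3[C@H]2CO[Si](C)(C)C(C)(C)C)ccc1OCc1ccccc1
F7 | step 12 | (E)-1-[2,4-bis(benzyloxy)-6-hydroxyphenyl]-3-[(2R,3S)-7-(benzyloxy)-2-[4-(benzyloxy)-3-methoxyphenyl]-3-{[(tert-butyldimethylsilyl)oxy]methyl}-2,3-dihydro-1-benzofuran-5-yl]prop-2-en-1-one | COc1cc([C@@H]2Oc3c(OCc4ccccc4)cc(/C=C/C(=O)c4c(O)cc(OCc5ccccc5)cc4OCc4ccccc4)cc3[C@H]2CO[Si](C)(C)C(C)(C)C)ccc1OCc1ccccc1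
F8 | step 12 | (2R)-5,7-bis(benzyloxy)-2-[(2R,3S)-7-(benzyloxy)-2-[4-(benzyloxy)-3-methoxyphenyl]-3-{[(tert-butyldimethylsilyl)oxy]methyl}-2,3-dihydro-1-benzofuran-5-yl]-2,3-dihydro-4H-chromen-4-one | COc1cc([C@@H]2Oc3c(OCc4ccccc4)cc([C@H]4CC(=O)c5c(OCc6ccccc6)cc(OCc6ccccc6)cc5O4)cc3[C@H]2CO[Si](C)(C)C(C)(C)C)ccc1OCc1ccccc1
F0 | step 14 | none | none
A1 | alternative 1 | (3R)-3-[(2R,3S)-7-(benzyloxy)-2-[4-(benzyloxy)-3-methoxyphenyl]-3-[(benzyloxy)methyl]-2,3-dihydro-1-benzofuran-5-yl]-3-[(tert-butyldimethylsilyl)oxy]-1-(2,4,6-trihydroxyphenyl)propan-1-one | COc1cc([C@@H]2Oc3c(OCc4ccccc4)cc([C@H](O[Si](C)(C)C(C)(C)C)CC(=O)c4c(O)cc(O)cc4O)cc3[C@H]2COCc4ccccc4)ccc1OCc1ccccc1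
A2 | alternative 1 | methyl (9R)-9-[(2R,3S)-7-(benzyloxy)-2-[4-(benzyloxy)-3-methoxyphenyl]-3-[(benzyloxy)methyl]-2,3-dihydro-1-benzofuran-5-yl]-9-[(tert-butyldimethylsilyl)oxy]-3,5,7-trioxononanoate | COc1cc([C@@H]2Oc3c(OCc4ccccc4)cc([C@H](O[Si](C)(C)C(C)(C)C)CC(=O)CC(=O)CC(=O)CC(=O)OC)cc3[C@H]2COCc4ccccc4)ccc1OCc1ccccc1
A3 | alternative 2 | (2S)-5,7-bis(benzyloxy)-2-[(2R,3S)-7-(benzyloxy)-2-[4-(benzyloxy)-3-methoxyphenyl]-3-{[(tert-butyldimethylsilyl)oxy]methyl}-2,3-dihydro-1-benzofuran-5-yl]-2,3-dihydro-4H-chromen-4-one (identical with 22) | COc1cc([C@@H]2Oc3c(OCc4ccccc4)cc([C@@H]4CC(=O)c5c(OCc6ccccc6)cc(OCc6ccccc6)cc5O4)cc3[C@H]2CO[Si](C)(C)C(C)(C)C)ccc1OCc1ccccc1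
A4 | alternative 2 | 5,7-bis(benzyloxy)-2-[(2R,3S)-7-(benzyloxy)-2-[4-(benzyloxy)-3-methoxyphenyl]-3-{[(tert-butyldimethylsilyl)oxy]methyl}-2,3-dihydro-1-benzofuran-5-yl]-4-methylidene-4H-1,3-benzodioxine (either configuration at the acetal carbon) | COc1cc([C@@H]2Oc3c(OCc4ccccc4)cc(C4OC(=C)c5c(OCc6ccccc6)cc(OCc6ccccc6)cc5O4)cc3[C@H]2CO[Si](C)(C)C(C)(C)C)ccc1OCc1ccccc1
A5 | alternative 3 | (2R,3S)-3-{[(tert-butyldimethylsilyl)oxy]methyl}-2-(4-hydroxy-3-methoxyphenyl)-7-(methoxymethoxy)-2,3-dihydro-1-benzofuran-5-carbaldehyde | COc1cc([C@@H]2Oc3c(OCOC)cc(C=O)cc3[C@H]2CO[Si](C)(C)C(C)(C)C)ccc1O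
A6 | alternative 3 | 3-[(2S)-1-[(tert-butyldimethylsilyl)oxy]-3-(4-hydroxy-3-methoxyphenyl)propan-2-yl]-4-hydroxy-5-(methoxymethoxy)benzaldehyde | O=Cc1cc(OCOC)c(O)c(c1)[C@H](Cc1ccc(O)c(OC)c1)CO[Si](C)(C)C(C)(C)C
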